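**Retrosynthetic overview**
1. Juglanin A (16) ⇐ 7-oxo compound 14 by hydrogenolysis of a C7 aryl ketone. The ketone is kept to the end because its hydrogen bond masks the ring-B 2-OH, so no protecting group is used.
2. 14 ⇐ phenol 13 (O-methylation) ⇐ ynol ether 11 by one gold-catalysed furan–ynol ether benzannulation that builds ring A and closes the 15-membered diaryl ether macrocycle in the same operation.
3. 11 ⇐ phenol 7 via dichlorovinyl ether 9; trichloroethylene supplies two ring-A carbons and the 3-substituted furan the other four.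
4. 7 ⇐ diketone 3 + furan-3-carbaldehyde (aldol, C=C hydrogenation); 3 ⇐ 2-methoxyresorcinol + 5-oxohexanoic acid (Friedel–Crafts acylation).
5. Ring order: ring B is bought; ring A and the macrocycle are formed together in step 6.

Assumption: the SMILES contains no stereocentre, so the target is achiral as drawn and no stereocontrol is needed. Chain carbons are called C1 (on ring A, the anisole ring) to C7 (on ring B, the phenol ring).

**Route**

Step 1
Reactants: 1 2-methoxybenzene-1,3-diol (2-methoxyresorcinol); 2 5-oxohexanoic acid
Product: 3 1-(2,4-dihydroxy-3-methoxyphenyl)hexane-1,5-dione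
Conditions: BF3·OEt2 (as solvent), 85 °C, 2 h; aq NaOAc work-up
Reagents that add atoms: none
Why: Friedel–Crafts (Nencki-type) C-acylation, in which BF3 activates the carboxylic acid and the doubly activated C4 position of the resorcinol (ortho to one OH, para to the other, C4 and C6 being equivalent) is acylated once, the hydrogen-bonded o-hydroxyaryl ketone formed being deactivated towards a second acylation; no stereocentre is formed.

Step 2
Reactants: 3 1-(2,4-dihydroxy-3-methoxyphenyl)hexane-1,5-dione; 4 furan-3-carbaldehyde
Product: 6 (E)-1-(2,4-dihydroxy-3-methoxyphenyl)-7-(furan-3-yl)hept-6-ene-1,5-dione, via aldol adduct 5 (not isolated)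
Conditions: NaOH (4 equiv), EtOH/H2O, 0 °C → rt; then aq HCl to pH 5
Reagents that add atoms: none
Why: Claisen–Schmidt crossed aldol condensation, in which the non-enolisable aldehyde is attacked by the methyl-side enolate of the dialkyl ketone (the aryl ketone is switched off as its bis-phenoxide) and E1cB dehydration of aldol 5 gives the conjugated (E)-enone; no stereocentre remains.

Step 3
Reactants: 6 (E)-1-(2,4-dihydroxy-3-methoxyphenyl)-7-(furan-3-yl)hept-6-ene-1,5-dione
Product: 7 1-(2,4-dihydroxy-3-methoxyphenyl)-7-(furan-3-yl)heptane-1,5-dione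
Conditions: H2 (1 atm), Pd/C (5%), EtOAc, rt, stopped after 1 equiv H2
Reagents that add atoms: none
Why: Heterogeneous catalytic hydrogenation, the conjugated disubstituted C=C being reduced much faster than the furan ring or the electron-rich aryl ketone under neutral conditions at 1 atm; no stereocentre is formed.

Step 4
Reactants: 7 1-(2,4-dihydroxy-3-methoxyphenyl)-7-(furan-3-yl)heptane-1,5-dione; 8 trichloroethylene
Product: 9 1-{4-[(E)-1,2-dichloroethenyloxy]-2-hydroxy-3-methoxyphenyl}-7-(furan-3-yl)heptane-1,5-dione
Conditions: K2CO3 (2 equiv), trichloroethylene (1.2 equiv), DMF, 65 °C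
Reagents that add atoms: none
Why: Greene-type dichlorovinylation (elimination–addition vinylic substitution), in which carbonate generates dichloroacetylene from trichloroethylene and the 4-phenoxide (para to the acyl group, not hydrogen-bonded) adds anti to it to give the (E)-1,2-dichlorovinyl ether, while the 2-OH stays locked in its hydrogen bond to the C7 carbonyl and does not react.

Step 5
Reactants: 9 1-{4-[(E)-1,2-dichloroethenyloxy]-2-hydroxy-3-methoxyphenyl}-7-(furan-3-yl)heptane-1,5-dione
Product: 11 1-[4-(ethynyloxy)-2-hydroxy-3-methoxyphenyl]-7-(furan-3-yl)heptane-1,5-dione, via chloroethynyl ether 10 (not isolated)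
Conditions: LiN(SiMe3)2 (3.3 equiv), THF, −78 °C; n-BuLi (5.7 equiv), −78 → −40 °C; sat. aq NH4Cl; chromatography on Et3N-deactivated silica
Reagents that add atoms: none
Why: Greene ynol ether synthesis with in situ enolate protection, in which LiN(SiMe3)2 first turns the phenol and both ketones into a lithium phenoxide and enolates that are inert to n-BuLi (3.3 equiv of which only re-form the amide base), after which n-BuLi deprotonates the dichlorovinyl ether, LiCl is lost to give chloroalkyne 10, and chlorine–lithium exchange gives the lithium acetylide that is protonated on quench; no stereocentre is involved.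

Step 6
Reactants: 11 1-[4-(ethynyloxy)-2-hydroxy-3-methoxyphenyl]-7-(furan-3-yl)heptane-1,5-dione
Product: 13 macrocyclic ring-A phenol (juglanin A skeleton bearing OH in place of the ring-A OMe and a C7 ketone), via arene oxide 12 (not isolated)
Conditions: [Au(IPr)(NTf2)] (5 mol%; IPr = 1,3-bis(2,6-diisopropylphenyl)imidazol-2-ylidene; monovalent gold), CH2Cl2, 4 Å MS, 23 °C, syringe-pump addition over 12 h to 0.5 mM
Reagents that add atoms: none
Why: Proposed new method: the cationic gold centre activates the aryl ynol ether at its oxygen-bearing carbon, which is attacked by C2 of the 3-alkylfuran (its most nucleophilic position), the cyclopropyl gold carbene so formed unravels the furan to a (Z)-dienal gold carbene, capture of the carbene by the carbonyl oxygen gives oxepine/arene oxide 12, and its opening with oxygen retained on the former alkyne CH carbon (the cation is stabilised by the adjacent aryloxy-bearing carbon and the para alkyl-bearing carbon) gives the 2-aryloxy-4-alkylphenol, so that ring A and the 15-membered ring close in the same event; the closest known reaction is the gold-catalysed furan–yne phenol synthesis (Hashmi phenol synthesis), here extended to a macrocyclising ynol ether case; no stereocentre is formed.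

Step 7
Reactants: 13 macrocyclic ring-A phenol
Product: 14 7-oxojuglanin A
Conditions: MeI (1.3 equiv), K2CO3 (1.5 equiv), acetone, 40 °C
Reagents that add atoms: iodomethane, CI
Why: Williamson O-methylation, in which only the free ring-A phenol is deprotonated and alkylated, whereas the ring-B 2-OH is masked by its strong intramolecular hydrogen bond to the C7 carbonyl (the usual selectivity of o-hydroxyaryl ketones).

Step 8
Reactants: 14 7-oxojuglanin A
Product: 16 juglanin A, via benzylic alcohol 15 (not isolated)
Conditions: H2 (4 atm), Pd/C (10%), AcOH, 50 °C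
Reagents that add atoms: none
Why: Catalytic hydrogenolysis of an electron-rich o-hydroxyaryl ketone, which is reduced via benzylic alcohol 15 to the methylene group while the dialkyl C3 ketone, the diaryl ether, the methyl ethers and the phenol are inert on palladium; the transient carbinol stereocentre is destroyed and the product has none.

**Compound list**
1 | 2-methoxybenzene-1,3-diol | COc1c(O)cccc1O | starting material
2 | 5-oxohexanoic acid | CC(=O)CCCC(=O)O | starting material
3 | 1-(2,4-dihydroxy-3-methoxyphenyl)hexane-1,5-dione | CC(=O)CCCC(=O)c1ccc(O)c(OC)c1O | intermediate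
4 | furan-3-carbaldehyde | O=Cc1ccoc1 | starting material
5 | 1-(2,4-dihydroxy-3-methoxyphenyl)-7-(furan-3-yl)-7-hydroxyheptane-1,5-dione (racemic aldol adduct) | OC(CC(=O)CCCC(=O)c1ccc(O)c(OC)c1O)c1ccoc1 | intermediate
6 | (E)-1-(2,4-dihydroxy-3-methoxyphenyl)-7-(furan-3-yl)hept-6-ene-1,5-dione | O=C(/C=C/c1ccoc1)CCCC(=O)c1ccc(O)c(OC)c1O | intermediate
7 | 1-(2,4-dihydroxy-3-methoxyphenyl)-7-(furan-3-yl)heptane-1,5-dione | O=C(CCc1ccoc1)CCCC(=O)c1ccc(O)c(OC)c1O | intermediate
8 | trichloroethylene | ClC=C(Cl)Cl | starting material
9 | 1-{4-[(E)-1,2-dichloroethenyloxy]-2-hydroxy-3-methoxyphenyl}-7-(furan-3-yl)heptane-1,5-dione | O=C(CCc1ccoc1)CCCC(=O)c1ccc(O/C(Cl)=C\Cl)c(OC)c1O | intermediate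
10 | 1-[4-(chloroethynyloxy)-2-hydroxy-3-methoxyphenyl]-7-(furan-3-yl)heptane-1,5-dione | ClC#COc1ccc(C(=O)CCCC(=O)CCc2ccoc2)c(O)c1OC | intermediate
11 | 1-[4-(ethynyloxy)-2-hydroxy-3-methoxyphenyl]-7-(furan-3-yl)heptane-1,5-dione | C#COc1ccc(C(=O)CCCC(=O)CCc2ccoc2)c(O)c1OC | intermediate
12 | arene oxide of 13 (epoxide across the ring-A carbon that becomes C–OH and its CH neighbour; racemic) | C1(Oc2ccc3c(O)c2OC)=CC(CCC(=O)CCCC3=O)=CC2OC12 | intermediate
13 | macrocyclic ring-A phenol (15-membered diaryl ether; ring A 4-hydroxy-3-aryloxy; C3 and C7 ketones; ring B 2-hydroxy-3-methoxy) | Oc1ccc2cc1Oc1ccc(c(O)c1OC)C(=O)CCCC(=O)CC2 | intermediate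
14 | 7-oxojuglanin A | COc1ccc2cc1Oc1ccc(c(O)c1OC)C(=O)CCCC(=O)CC2 | intermediate
15 | 7-hydroxyjuglanin A (racemic benzylic alcohol) | COc1ccc2cc1Oc1ccc(c(O)c1OC)C(O)CCCC(=O)CC2 | intermediate
16 | juglanin A | COc1ccc2cc1Oc1ccc(c(O)c1OC)CCCCC(=O)CC2 | target

**Totals**
Total step count: 8. Longest linear sequence: 8 steps (1 → 16).

**Steps most likely to fail, with fallbacks**

Step 6 (key step). The furan may attack through C5 instead of C2, which would give the 16-membered para isomer. It may also stop at hydroarylation of the ynol ether, or oligomerise. The fallback sets out from 3 and returns at 14, buying ring A instead of building it. Claisen–Schmidt condensation of 3 with 3-bromo-4-methoxybenzaldehyde gives (E)-7-(3-bromo-4-methoxyphenyl)-1-(2,4-dihydroxy-3-methoxyphenyl)hept-6-ene-1,5-dione F5. Hydrogenation with RhCl(PPh3)3 saturates the enone without touching the C–Br bond to give 7-(3-bromo-4-methoxyphenyl)-1-(2,4-dihydroxy-3-methoxyphenyl)heptane-1,5-dione F6. Intramolecular Ullmann etherification (copper iodide CuI, N,N-dimethylglycine, Cs2CO3, dioxane, high dilution) between the non-chelated 4-OH and the aryl bromide then closes the macrocycle directly to 14.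

Step 5. Incomplete enolisation would let n-BuLi add to a ketone, and the polyanion may be poorly soluble. The fallback sets out from 9 and returns at 11, using redox protection instead of enolate protection. NaBH4 in MeOH reduces both ketones to 1-{4-[(E)-1,2-dichloroethenyloxy]-2-hydroxy-3-methoxyphenyl}-7-(furan-3-yl)heptane-1,5-diol F3. n-BuLi alone (the three OH groups become inert lithium salts) then gives 1-[4-(ethynyloxy)-2-hydroxy-3-methoxyphenyl]-7-(furan-3-yl)heptane-1,5-diol F4. Parikh–Doering oxidation (SO3·pyridine, DMSO, i-Pr2NEt) restores both ketones to give 11.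

Step 1. The free ketone of 2 can condense with the very electron-rich resorcinol, or the 1,5-diketone product can cyclise (intramolecular aldol) under BF3. The fallback sets out from 1 and returns at 3, acylating with a partner that has no ketone. Glutaric anhydride with AlCl3 in nitrobenzene gives 5-(2,4-dihydroxy-3-methoxyphenyl)-5-oxopentanoic acid F1. Carbonyldiimidazole followed by MeNHOMe·HCl gives 5-(2,4-dihydroxy-3-methoxyphenyl)-N-methoxy-N-methyl-5-oxopentanamide F2. Excess MeMgBr (the aryl ketone is shielded as its magnesium phenoxide chelate) then gives 3.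

**Further compounds**
F1 | step 1 | 5-(2,4-dihydroxy-3-methoxyphenyl)-5-oxopentanoic acid | OC(=O)CCCC(=O)c1ccc(O)c(OC)c1O
F2 | step 1 | 5-(2,4-dihydroxy-3-methoxyphenyl)-N-methoxy-N-methyl-5-oxopentanamide | CON(C)C(=O)CCCC(=O)c1ccc(O)c(OC)c1O
F3 | step 5 | 1-{4-[(E)-1,2-dichloroethenyloxy]-2-hydroxy-3-methoxyphenyl}-7-(furan-3-yl)heptane-1,5-diol | OC(CCc1ccoc1)CCCC(O)c1ccc(O/C(Cl)=C\Cl)c(OC)c1O
F4 | step 5 | 1-[4-(ethynyloxy)-2-hydroxy-3-methoxyphenyl]-7-(furan-3-yl)heptane-1,5-diol | C#COc1ccc(C(O)CCCC(O)CCc2ccoc2)c(O)c1OC
F5 | step 6 | (E)-7-(3-bromo-4-methoxyphenyl)-1-(2,4-dihydroxy-3-methoxyphenyl)hept-6-ene-1,5-dione | COc1ccc(/C=C/C(=O)CCCC(=O)c2ccc(O)c(OC)c2O)cc1Br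
F6 | step 6 | 7-(3-bromo-4-methoxyphenyl)-1-(2,4-dihydroxy-3-methoxyphenyl)heptane-1,5-dione | COc1ccc(CCC(=O)CCCC(=O)c2ccc(O)c(OC)c2O)cc1Br
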